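−0.0900 mM is the number to hold for this flask. It is the flask's partner margin M: partner charged minus solid substrate and protic impurity charged, counted one for one by my assumption, so zero means exact cover.

| flask | solid substrate | partner | protic impurity | remark | time |
|---|---|---|---|---|---|
| Monday's | 0.20 mM | 0.53 equiv | 0.10 mM | run made earlier |  |
| Saturday's | 0.20 mM | 2.1 equiv | 0.10 mM | run made earlier |  |
| Thursday's | 0.20 mM | 1.05 equiv | 0.15 mM | run made earlier |  |
| flask | 0.20 mM | 1.05 equiv | 0.100 mM |  | 2.0 min |

Saturday's run sits above that zero at 0.120 mM, and you read 80.9% target at 90.0 s.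

| run | time / s | target / % | dissolved substrate / % |
|---|---|---|---|
| Monday's | 20.0 | 5.4 | 16.6 |
| Monday's | 40.0 | 13.9 | 22.1 |
| Monday's | 60.0 | 19.2 | 26.0 |
| Monday's | 80.0 | 23.6 | 28.7 |
| Monday's | 90.0 | 24.8 | 30.5 |
| Saturday's | 10.0 | 5.8 | 7.0 |
| Saturday's | 15.0 | 10.6 | 8.3 |
| Saturday's | 25.0 | 21.0 | 9.6 |
| Saturday's | 50.0 | 46.0 | 12.1 |
| Saturday's | 90.0 | 80.9 | 14.7 |
| Thursday's | 10.0 | 3.1 | 10.0 |
| Thursday's | 25.0 | 13.2 | 15.0 |
| Thursday's | 40.0 | 21.6 | 18.2 |
| Thursday's | 60.0 | 30.9 | 22.0 |
| Thursday's | 90.0 | 41.5 | 26.4 |

(scatter of a reading: 0.3 percentage points)

But Thursday's run, with the flask's partner and more protic impurity, sits at −0.140 mM and reads 41.5% at the same time. So the flask lies between them, yet below zero, which makes partner its limiting reagent. My reckoning: when no partner stands in this flask, the substrate left, solid and dissolved counted together, and the protic impurity left should add up to the size of M, 0.0900 mM.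

- as a solid, counted per litre of solution: solid substrate
- the numbers in the tables scatter with a standard deviation of 0.3 percentage points
- at the start none of the solid substrate is in solution
- dissolved substrate means what is dissolved; the solid is not counted in it

* target at 2.0 min, in percent of the solid substrate charged
* concentration of dissolved substrate in solution at 2.0 min, in percent of saturation

The forecast gives 55% and 80% of saturation, holding that “The impurity does not kill partner instantly”.

The flask gives 56.3% and 78.3% of saturation, so the forecast stands.

    solid substrate ⇌ dissolved substrate, rate k1*(cs1 - [dissolved substrate]) while solid is left; crystals form when [dissolved substrate] > cs1 (solubility = 0.0720 mM, k = 0.0420 /s)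
    dissolved substrate + partner → target (k = 340 /M/s)
    partner + protic impurity → quenched reagent (k = 130 /M/s)

At 20.0 min the flask has 0% partner and 0% solid substrate, and its dissolved substrate and protic impurity add up to 0.0900 mM, the size of M. Now take the neighbour with 2.60 equiv of partner: the same reckoning gives M = 0.220 mM, above zero, so partner should outlast substrate and protic impurity. At 2.00 min that neighbour holds 99.1% target, 0.679% of its protic impurity, and 0.223 mM of partner.

The runs were computed on assumed constants; the scatter is artificial.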